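## Retrosynthetic overview

1. The acetate, the free acid and the free allylic alcohol are set last. The 13E side-chain alkene is carried through ring formation as its epoxide, because a free third alkene would be attacked by the C8 radical, and is returned by stereospecific deoxygenation.
2. Key disconnection: C4–C5 and C9–C10 in one operation, by oxidative radical bicyclization of the dilithium alkoxide–enolate of an acyclic (3R)-β-hydroxy-α-methyl ester. Ring A closes first (C4 radical onto C5), then ring B (C10 radical onto C9), and the C8 radical is oxidised to the exocyclic alkene.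
3. The single C3 carbinol, from Noyori hydrogenation of a β-keto ester, relays its configuration to C4, C5, C9 and C10 through a chelated chair–chair transition state.
4. The β-keto ester comes from γ-alkylation of the dianion of tert-butyl 2-methylacetoacetate with 12-bromofarnesyl acetate, made from (2E,6E)-farnesyl acetate by allylic oxidation and bromination.

Assumption: tert-butyl 2-methylacetoacetate and (2E,6E)-farnesyl acetate are taken as catalogue compounds; acyclic intermediates are numbered as hexadecanoates, bicyclic ones with labdane numbering (C18 = the 4α carboxyl carbon).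

## Route

Step 1
Reactants: 1 (2E,6E)-3,7,11-trimethyldodeca-2,6,10-trien-1-yl acetate ((2E,6E)-farnesyl acetate)
Product: 2 (2E,6E,10E)-12-hydroxy-3,7,11-trimethyldodeca-2,6,10-trien-1-yl acetate
Conditions: SeO2 (0.3 equiv), t-BuOOH (3 equiv), salicylic acid (0.1 equiv), CH2Cl2, 23 °C
Reagents that add atoms: selenium dioxide O=[Se]=O; tert-butyl hydroperoxide CC(C)(C)OO
Why: Sharpless catalytic SeO2/t-BuOOH allylic oxidation (ene reaction then [2,3]-sigmatropic shift) attacks the most electron-rich terminal alkene at its E-methyl group and gives the (10E)-allylic alcohol, while the acetate-deactivated 2,3-alkene and the internal alkene react more slowly.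

Step 2
Reactants: 2 (2E,6E,10E)-12-hydroxy-3,7,11-trimethyldodeca-2,6,10-trien-1-yl acetate
Product: 3 (2E,6E,10E)-12-bromo-3,7,11-trimethyldodeca-2,6,10-trien-1-yl acetate
Conditions: CBr4, PPh3, CH2Cl2, −20 → 0 °C
Reagents that add atoms: tetrabromomethane BrC(Br)(Br)Br
Why: Appel bromination replaces the primary allylic hydroxyl by SN2 displacement of the oxyphosphonium group, without allylic shift or loss of the E geometry, and leaves the acetate alone.

Step 3
Reactants: 3 (2E,6E,10E)-12-bromo-3,7,11-trimethyldodeca-2,6,10-trien-1-yl acetate; 4 tert-butyl 2-methyl-3-oxobutanoate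
Product: 6 tert-butyl (6E,10E,14E)-16-acetoxy-2,6,10,14-tetramethyl-3-oxohexadeca-6,10,14-trienoate (racemic at C2), via sodium lithium dienolate 5 (not isolated)
Conditions: 4 (1.3 equiv), NaH, THF, 0 °C; n-BuLi, 0 °C; then 3, −78 → −30 °C; aq NH4Cl
Reagents that add atoms: none
Why: Huckin–Weiler dianion alkylation: the terminal carbanion of 5 is the more nucleophilic site and displaces the allylic bromide by SN2 at −78 °C, much faster than it attacks the acetate; the C2 centre formed is of no consequence.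

Step 4
Reactants: 6 tert-butyl (6E,10E,14E)-16-acetoxy-2,6,10,14-tetramethyl-3-oxohexadeca-6,10,14-trienoate
Product: 8 tert-butyl (3R,6E,10E,14E)-3,16-dihydroxy-2,6,10,14-tetramethylhexadeca-6,10,14-trienoate (both C2 epimers), via acetoxy hydroxy ester 7 (not isolated)
Conditions: RuCl2[(R)-BINAP] (1 mol%), H2 (4 atm), MeOH, 50 °C; vent; then K2CO3 (0.3 equiv), 23 °C
Reagents that add atoms: none
Why: Noyori asymmetric hydrogenation of the β-keto ester with the (R)-BINAP–RuCl2 catalyst sets C3 as R in both C2 epimers (which converge in step 6) and does not touch the trisubstituted alkenes; carbonate-catalysed methanolysis (Zemplén-type transesterification) then removes the acetate while the tert-butyl ester resists.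

Step 5
Reactants: 8 tert-butyl (3R,6E,10E,14E)-3,16-dihydroxy-2,6,10,14-tetramethylhexadeca-6,10,14-trienoate
Product: 10 tert-butyl (3R,6E,10E,14S,15S)-16-[(tert-butyldiphenylsilyl)oxy]-14,15-epoxy-3-hydroxy-2,6,10,14-tetramethylhexadeca-6,10-dienoate, via epoxy diol 9 (not isolated)
Conditions: Ti(OiPr)4 (0.2 equiv), L-(+)-diethyl tartrate (0.25 equiv), t-BuOOH (1.2 equiv), 4 Å MS, CH2Cl2, −20 °C; then Et3N, DMAP (cat.), TBDPSCl (1.3 equiv), −20 → 0 °C
Reagents that add atoms: tert-butyl hydroperoxide CC(C)(C)OO; tert-butyl(chloro)diphenylsilane CC(C)(C)[Si](Cl)(c1ccccc1)c1ccccc1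
Why: Katsuki–Sharpless asymmetric epoxidation is directed by the allylic hydroxyl, so only the 14,15-alkene reacts (L-(+)-tartrate gives the 14S,15S epoxide, which stores the E geometry and removes this alkene from the radical cascade), and the bulky silyl chloride then caps only the primary alcohol in the same flask.

Step 6
Reactants: 10 tert-butyl (3R,6E,10E,14S,15S)-16-[(tert-butyldiphenylsilyl)oxy]-14,15-epoxy-3-hydroxy-2,6,10,14-tetramethylhexadeca-6,10-dienoate
Product: 12 tert-butyl (3R,4S,5R,9S,10R,13S,14S)-15-[(tert-butyldiphenylsilyl)oxy]-13,14-epoxy-3-hydroxylabd-8(17)-en-18-oate (3α-OH axial; 4α-CO2tBu; 4β-CH3), via dilithium alkoxide enolate 11 (not isolated)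
Conditions: LiN(iPr)2 (2.2 equiv), THF, −78 → −30 °C; then added slowly to Cu(O2CCH(Et)Bu)2 (2.5 equiv), THF, −30 → 0 °C, argon
Reagents that add atoms: none
Why: Proposed new method: the Fráter–Seebach-type dianion 11 is oxidised by divalent copper (closest precedent: Rathke-type copper carboxylate oxidation of ester enolates) to a planar tertiary α-ester radical (both C2 epimers converge) that stays chelated through the C3 alkoxide and the ester carbonyl (Guindon-type chelate control), so in the chair transition state the C3–O bond lies in the chelate plane (axial, 3α) and the ester is equatorial (4α, methyl 4β); this electrophilic radical adds 6-endo to C5 of the E-alkene (ring A), the C10 radical adds 6-endo to C9 through a second chair (ring B, trans-decalin, side chain equatorial), and the C8 radical is captured by a second divalent copper carboxylate and loses a methyl hydrogen (Kochi oxidative elimination, as in Snider's Mn(OAc)3/Cu(OAc)2 polyene cyclizations) to give mainly the exocyclic alkene; the epoxide leaves no third alkene, so the cascade must stop at two rings.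

Step 7
Reactants: 12 tert-butyl (3R,4S,5R,9S,10R,13S,14S)-15-[(tert-butyldiphenylsilyl)oxy]-13,14-epoxy-3-hydroxylabd-8(17)-en-18-oate
Product: 13 tert-butyl (3R,4S,5R,9S,10R,13S,14S)-3-acetoxy-15-[(tert-butyldiphenylsilyl)oxy]-13,14-epoxylabd-8(17)-en-18-oate
Conditions: Ac2O, DMAP, pyridine, 23 °C
Reagents that add atoms: acetic anhydride CC(=O)OC(C)=O
Why: DMAP-catalysed acetylation (Steglich-type acyl transfer) of the only free hydroxyl; the axial C3 carbinol keeps its configuration because no bond to C3 is broken.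

Step 8
Reactants: 13 tert-butyl (3R,4S,5R,9S,10R,13S,14S)-3-acetoxy-15-[(tert-butyldiphenylsilyl)oxy]-13,14-epoxylabd-8(17)-en-18-oate
Product: 14 tert-butyl (3R,4S,5R,9S,10R,13E)-3-acetoxy-15-[(tert-butyldiphenylsilyl)oxy]labda-8(17),13-dien-18-oate
Conditions: dimethyl diazomalonate (1.5 equiv, slow addition), Rh2(OAc)4 (2 mol%), benzene, 80 °C
Reagents that add atoms: none
Why: Martin–Ganem-type deoxygenation: the rhodium carbenoid is captured by the basic epoxide oxygen faster than by the hindered alkenes, and the oxonium ylide collapses to alkene plus oxomalonate with retention, so the trans-epoxide returns the 13E alkene; no hydroxyl is free for O–H insertion.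

Step 9
Reactants: 14 tert-butyl (3R,4S,5R,9S,10R,13E)-3-acetoxy-15-[(tert-butyldiphenylsilyl)oxy]labda-8(17),13-dien-18-oate
Product: 16 (3R,4S,5R,9S,10R,13E)-3-acetoxy-15-[(tert-butyldiphenylsilyl)oxy]labda-8(17),13-dien-18-oic acid, via trimethylsilyl ester 15 (not isolated)
Conditions: Me3SiOTf (3 equiv), 2,6-lutidine (4 equiv), CH2Cl2, 0 → 23 °C; then pH 5 aqueous buffer
Reagents that add atoms: none
Why: Silyl triflate-mediated tert-butyl ester cleavage goes by alkyl–oxygen fission (loss of isobutene), so the neopentyl acyl carbon is never attacked and the acetate, the lutidine-buffered alkenes and the silyl ether survive; the trimethylsilyl ester hydrolyses on work-up.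

Step 10
Reactants: 16 (3R,4S,5R,9S,10R,13E)-3-acetoxy-15-[(tert-butyldiphenylsilyl)oxy]labda-8(17),13-dien-18-oic acid
Product: 17 (3R,4S,5R,9S,10R,13E)-3-acetoxy-15-hydroxylabda-8(17),13-dien-18-oic acid (CNP0395853.2)
Conditions: Bu4NF (2.5 equiv), THF, 0 → 23 °C
Reagents that add atoms: none
Why: Fluoride-induced desilylation (driven by the Si–F bond) frees the primary allylic alcohol without touching the hindered axial acetate or either alkene, and gives the target with C3 from step 4, C4, C5, C9 and C10 from step 6 and the 13E alkene from step 8.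

## Compound list

1 | (2E,6E)-3,7,11-trimethyldodeca-2,6,10-trien-1-yl acetate | CC(C)=CCC/C(C)=C/CC/C(C)=C/COC(C)=O | starting material
2 | (2E,6E,10E)-12-hydroxy-3,7,11-trimethyldodeca-2,6,10-trien-1-yl acetate | OC/C(C)=C/CC/C(C)=C/CC/C(C)=C/COC(C)=O | intermediate
3 | (2E,6E,10E)-12-bromo-3,7,11-trimethyldodeca-2,6,10-trien-1-yl acetate | BrC/C(C)=C/CC/C(C)=C/CC/C(C)=C/COC(C)=O | intermediate
4 | tert-butyl 2-methyl-3-oxobutanoate | CC(=O)C(C)C(=O)OC(C)(C)C | starting material
5 | sodium lithium dienolate of 4 | [Na+].[Li+].C=C([O-])C(C)=C([O-])OC(C)(C)C | intermediate (not isolated)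
6 | tert-butyl (6E,10E,14E)-16-acetoxy-2,6,10,14-tetramethyl-3-oxohexadeca-6,10,14-trienoate | CC(C(=O)OC(C)(C)C)C(=O)CC/C(C)=C/CC/C(C)=C/CC/C(C)=C/COC(C)=O | intermediate
7 | tert-butyl (3R,6E,10E,14E)-16-acetoxy-3-hydroxy-2,6,10,14-tetramethylhexadeca-6,10,14-trienoate | CC(C(=O)OC(C)(C)C)[C@H](O)CC/C(C)=C/CC/C(C)=C/CC/C(C)=C/COC(C)=O | intermediate (not isolated)
8 | tert-butyl (3R,6E,10E,14E)-3,16-dihydroxy-2,6,10,14-tetramethylhexadeca-6,10,14-trienoate | CC(C(=O)OC(C)(C)C)[C@H](O)CC/C(C)=C/CC/C(C)=C/CC/C(C)=C/CO | intermediate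
9 | tert-butyl (3R,6E,10E,14S,15S)-14,15-epoxy-3,16-dihydroxy-2,6,10,14-tetramethylhexadeca-6,10-dienoate | CC(C(=O)OC(C)(C)C)[C@H](O)CC/C(C)=C/CC/C(C)=C/CC[C@]1(C)O[C@H]1CO | intermediate (not isolated)
10 | tert-butyl (3R,6E,10E,14S,15S)-16-[(tert-butyldiphenylsilyl)oxy]-14,15-epoxy-3-hydroxy-2,6,10,14-tetramethylhexadeca-6,10-dienoate | CC(C(=O)OC(C)(C)C)[C@H](O)CC/C(C)=C/CC/C(C)=C/CC[C@]1(C)O[C@H]1CO[Si](c1ccccc1)(c1ccccc1)C(C)(C)C | intermediate
11 | dilithium alkoxide enolate of 10 | [Li+].[Li+].CC(=C([O-])OC(C)(C)C)[C@H]([O-])CC/C(C)=C/CC/C(C)=C/CC[C@]1(C)O[C@H]1CO[Si](c1ccccc1)(c1ccccc1)C(C)(C)C | intermediate (not isolated)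
12 | tert-butyl (3R,4S,5R,9S,10R,13S,14S)-15-[(tert-butyldiphenylsilyl)oxy]-13,14-epoxy-3-hydroxylabd-8(17)-en-18-oate | C=C1CC[C@@H]2[C@](C)(CC[C@@H](O)[C@@]2(C)C(=O)OC(C)(C)C)[C@H]1CC[C@]3(C)O[C@H]3CO[Si](c4ccccc4)(c4ccccc4)C(C)(C)C | intermediate
13 | tert-butyl (3R,4S,5R,9S,10R,13S,14S)-3-acetoxy-15-[(tert-butyldiphenylsilyl)oxy]-13,14-epoxylabd-8(17)-en-18-oate | C=C1CC[C@@H]2[C@](C)(CC[C@@H](OC(C)=O)[C@@]2(C)C(=O)OC(C)(C)C)[C@H]1CC[C@]3(C)O[C@H]3CO[Si](c4ccccc4)(c4ccccc4)C(C)(C)C | intermediate
14 | tert-butyl (3R,4S,5R,9S,10R,13E)-3-acetoxy-15-[(tert-butyldiphenylsilyl)oxy]labda-8(17),13-dien-18-oate | C=C1CC[C@@H]2[C@](C)(CC[C@@H](OC(C)=O)[C@@]2(C)C(=O)OC(C)(C)C)[C@H]1CC/C(C)=C/CO[Si](c3ccccc3)(c3ccccc3)C(C)(C)C | intermediate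
15 | trimethylsilyl (3R,4S,5R,9S,10R,13E)-3-acetoxy-15-[(tert-butyldiphenylsilyl)oxy]labda-8(17),13-dien-18-oate | C=C1CC[C@@H]2[C@](C)(CC[C@@H](OC(C)=O)[C@@]2(C)C(=O)O[Si](C)(C)C)[C@H]1CC/C(C)=C/CO[Si](c3ccccc3)(c3ccccc3)C(C)(C)C | intermediate (not isolated)
16 | (3R,4S,5R,9S,10R,13E)-3-acetoxy-15-[(tert-butyldiphenylsilyl)oxy]labda-8(17),13-dien-18-oic acid | C=C1CC[C@@H]2[C@](C)(CC[C@@H](OC(C)=O)[C@@]2(C)C(=O)O)[C@H]1CC/C(C)=C/CO[Si](c3ccccc3)(c3ccccc3)C(C)(C)C | intermediate
17 | (3R,4S,5R,9S,10R,13E)-3-acetoxy-15-hydroxylabda-8(17),13-dien-18-oic acid | C=C1CC[C@@H]2[C@](C)(CC[C@@H](OC(C)=O)[C@@]2(C)C(=O)O)[C@H]1CC/C(C)=C/CO | target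

## Step count and risks

Total step count: 10. Longest linear sequence: 10 steps (1 → 17); 4 is bought.

The three steps most likely to fail:

Step 6 (bicyclization). The copper-mediated enolate oxidation may be inefficient, chelate control may be incomplete, or the C8 oxidation may give endocyclic alkene isomers. The fallback sets out from 11 and comes back at 12. Dianion 11 is quenched at −78 °C with PhSeBr to give the α-phenylselanyl β-hydroxy ester F1. Irradiation of F1 (sunlamp, benzene, catalytic (Bu3Sn)2) starts a phenylselanyl group-transfer radical chain that effects the same two 6-endo closures, with the intramolecular O–H···O=C hydrogen bond taking the place of the lithium chelate, and ends at the tertiary C8 selenide F2. Oxidation of F2 (H2O2, pyridine, 0 °C) gives a selenoxide whose syn-elimination can only reach the freely rotating methyl hydrogens, which gives 12 with the exocyclic alkene.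

Step 8 (epoxide deoxygenation). The carbenoid may cyclopropanate an alkene, or the oxomalonate by-product may react with the exocyclic alkene in an ene reaction. The fallback sets out from 13 and comes back at 14. Thiourea in methanol at 50 °C exchanges oxygen for sulfur with inversion at both carbons and gives the trans-thiirane F3. PPh3 in toluene at 90 °C then removes the sulfur stereospecifically and gives 14 with the 13E alkene.

Step 3 (dianion alkylation beside an acetate). The doubly charged nucleophile may acylate on the acetate, or give low γ-selectivity with the α-methyl acetoacetate. The fallback sets out from 3 and comes back at 6. Bromide 3 is alkylated at −78 °C with lithiated N-cyclohexylacetaldimine to give the imine F4. Aqueous oxalic acid hydrolyses F4 to the aldehyde F5. Aldol addition of the lithium enolate of tert-butyl propionate (LiN(iPr)2, THF, −78 °C) gives the β-hydroxy ester F6. Dess–Martin periodinane oxidises F6 to the β-keto ester 6.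

Further compounds
F1 | step 6 | tert-butyl (3R,6E,10E,14S,15S)-16-[(tert-butyldiphenylsilyl)oxy]-14,15-epoxy-3-hydroxy-2,6,10,14-tetramethyl-2-(phenylselanyl)hexadeca-6,10-dienoate | CC([Se]c1ccccc1)(C(=O)OC(C)(C)C)[C@H](O)CC/C(C)=C/CC/C(C)=C/CC[C@]2(C)O[C@H]2CO[Si](c3ccccc3)(c3ccccc3)C(C)(C)C
F2 | step 6 | tert-butyl (3R,4S,5R,9R,10S,13S,14S)-15-[(tert-butyldiphenylsilyl)oxy]-13,14-epoxy-3-hydroxy-8-(phenylselanyl)labdan-18-oate | CC1([Se]c2ccccc2)CC[C@@H]2[C@](C)(CC[C@@H](O)[C@@]2(C)C(=O)OC(C)(C)C)[C@H]1CC[C@]3(C)O[C@H]3CO[Si](c4ccccc4)(c4ccccc4)C(C)(C)C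
F3 | step 8 | tert-butyl (3R,4S,5R,9S,10R,13R,14R)-3-acetoxy-15-[(tert-butyldiphenylsilyl)oxy]-13,14-epithiolabd-8(17)-en-18-oate | C=C1CC[C@@H]2[C@](C)(CC[C@@H](OC(C)=O)[C@@]2(C)C(=O)OC(C)(C)C)[C@H]1CC[C@@]3(C)S[C@@H]3CO[Si](c4ccccc4)(c4ccccc4)C(C)(C)C
F4 | step 3 | (2E,6E,10E)-14-(cyclohexylimino)-3,7,11-trimethyltetradeca-2,6,10-trien-1-yl acetate | C1CCCCC1N=CCC/C(C)=C/CC/C(C)=C/CC/C(C)=C/COC(C)=O
F5 | step 3 | (2E,6E,10E)-3,7,11-trimethyl-14-oxotetradeca-2,6,10-trien-1-yl acetate | O=CCC/C(C)=C/CC/C(C)=C/CC/C(C)=C/COC(C)=O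
F6 | step 3 | tert-butyl (6E,10E,14E)-16-acetoxy-3-hydroxy-2,6,10,14-tetramethylhexadeca-6,10,14-trienoate | CC(C(=O)OC(C)(C)C)C(O)CC/C(C)=C/CC/C(C)=C/CC/C(C)=C/COC(C)=O
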